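Cuts: the benzyl group on O3' (removed last). In ring A, the C4a–C5 bond (electrocyclization) and the C8–C8a bond (organolithium addition to a squarate carbonyl). In ring C, the O1–C8a and C2–C3 bonds (γ-pyrone synthesis from an aroyl chloride and 4-methoxybutenone).
Enabling feature: C5, C6, C7, C8 and C8a of ring A carry oxygen in an unbroken row and only O5 is unalkylated. C5–C8 are therefore the four carbons of dimethyl squarate, and C8a=C4a is the C2=C3 enol ether bond of a 4-pyranone that already is ring C.
Forward order: ring B is bought and ring C is built as a 2-aryl-4-pyranone. The four-membered ring is attached at the future C8a and its carbinol is methylated. Ring A closes last by thermal ring expansion, and hydrogenolysis ends the route.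
Stereochemistry: the target has no stereocentre. The one stereocentre met on the way (the quaternary cyclobutenone carbon) is racemic and becomes the planar C8.

Key step: step 5

Remark: flavone numbering is used for rings A and C; the free α-carbon C6 of the 2-aryl-4-pyranone is called C2 of the pyranonyl group once the cyclobutenone is attached and ends as C8a; all cyclobutenones are racemic.

Step 1
Reactants: 1 3-(benzyloxy)-4-methoxybenzoic acid
Product: 2 3-(benzyloxy)-4-methoxybenzoyl chloride
Conditions: (COCl)2, DMF (cat.), CH2Cl2, 0 °C → rt; evaporate, use crude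
Reagents that add atoms: oxalyl chloride, O=C(Cl)C(=O)Cl
Why: Acid chloride formation through the chloroiminium species from (COCl)2 and DMF runs cold and without strong acid, so both aryl ethers should stay intact.

Step 2
Reactants: 2 3-(benzyloxy)-4-methoxybenzoyl chloride; 3 (E)-4-methoxybut-3-en-2-one
Product: 6 2-[3-(benzyloxy)-4-methoxyphenyl]-4H-pyran-4-one, via lithium dienolate 4 (not isolated), via methoxyenedione 5 (not isolated)
Conditions: 3 (2 equiv), LiN(SiMe3)2 (2 equiv), THF, −78 °C; 2 (1 equiv), −78 → 0 °C; aq. NH4Cl; crude 5, CF3CO2H (cat.), toluene, rt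
Reagents that add atoms: none
Why: Kinetic deprotonation of the methyl group of 3 gives a cross-conjugated dienolate whose Claisen-type C-acylation by 2 forms 5 (the second equivalent of 4 absorbs its acidic proton), and acid then drives addition of the aroyl enol oxygen to the methoxyvinyl carbon with loss of methanol, the established γ-pyrone synthesis from 4-methoxybutenone and acid chlorides.

Step 3
Reactants: 6 2-[3-(benzyloxy)-4-methoxyphenyl]-4H-pyran-4-one; 7 dimethyl squarate
Product: 10 rac-4-{6-[3-(benzyloxy)-4-methoxyphenyl]-4-oxo-4H-pyran-2-yl}-4-hydroxy-2,3-dimethoxycyclobut-2-en-1-one, via 6-lithiopyranone 8 (not isolated), via lithium alkoxide 9 (not isolated)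
Conditions: lithium 2,2,6,6-tetramethylpiperidide (LiTMP, 1.1 equiv, from the amine and n-BuLi), THF, −78 °C, 6 added to the base, short ageing; 7 (1.3 equiv), THF, −78 °C; aq. NH4Cl at −78 °C
Reagents that add atoms: none
Why: C6–H is the only proton next to the ring oxygen and the most acidic site of a γ-pyrone (chromones are metalated at the corresponding C2), so the hindered amide should give 8 by α-lithiation without adding to the ring, and organolithiums add 1,2 to one of the two equivalent carbonyl groups of dimethyl squarate at −78 °C, setting the quaternary carbon as a racemate.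

Step 4
Reactants: 10 rac-4-{6-[3-(benzyloxy)-4-methoxyphenyl]-4-oxo-4H-pyran-2-yl}-4-hydroxy-2,3-dimethoxycyclobut-2-en-1-one
Product: 11 rac-4-{6-[3-(benzyloxy)-4-methoxyphenyl]-4-oxo-4H-pyran-2-yl}-2,3,4-trimethoxycyclobut-2-en-1-one
Conditions: MeI (10 equiv), Ag2O (2 equiv), 4 Å MS, MeCN, rt, dark
Reagents that add atoms: methyl iodide, CI
Why: Purdie methylation alkylates the acidic tertiary carbinol under nearly neutral conditions, which avoids alkoxide-induced opening of the cyclobutenone and, unlike methyl triflate, should not alkylate the pyranone carbonyl oxygen to a pyrylium salt.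

Step 5
Reactants: 11 rac-4-{6-[3-(benzyloxy)-4-methoxyphenyl]-4-oxo-4H-pyran-2-yl}-2,3,4-trimethoxycyclobut-2-en-1-one
Product: 14 3'-O-benzylgardenin D (3'-benzyloxy-5-hydroxy-4',6,7,8-tetramethoxyflavone), via dienylketene 12 (not isolated), via cyclohexadienone 13 (not isolated)
Conditions: p-xylene (0.01 M, degassed), 138 °C, Ar
Reagents that add atoms: none
Why: Heating breaks the C1–C4 bond of 11 in a conrotatory four-electron ring opening in which the donor methoxy group on C4 turns outward, so dienylketene 12 forms with the pyranonyl group on the ketene side of the new C=C bond. The ketene carbon then bonds to pyranone C3 in a thermal disrotatory six-electron electrocyclization of the ketene C=C, the central C=C and the pyranone C2=C3 bond, which closes the six-membered carbocycle (ring A) through the C4a–C5 bond and gives 13. The C4a proton of 13 lies between two carbonyl groups, so enolisation to the phenol, hydrogen-bonded to the C4 carbonyl, should be fast and make the sequence irreversible. The closest known reaction type is the Moore ring expansion of 4-alkenyl-, 4-aryl- and 4-heteroaryl-4-alkoxycyclobutenones to hydroquinone monoethers; since that reaction closes even onto benzene rings, the weakly aromatic pyranone, whose C3 is the nucleophilic β-carbon of an enol ether and so matches the electrophilic ketene carbon, should react at least as readily. No lasting stereocentre is made: the racemic C4 of 11 becomes the planar C8 and the transient C4a centre of 13 is erased on tautomerisation. The step needs torquoselectivity, secured by the C4 methoxy donor, site selectivity, secured because pyranone C2 has C3 as its only carbon neighbour in the ring, and differentiation of the four squarate-derived oxygens at C5–C8, secured because only the ketene oxygen arrives without a methyl group.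

Step 6
Reactants: 14 3'-O-benzylgardenin D
Product: 15 gardenin D (3',5-dihydroxy-4',6,7,8-tetramethoxyflavone)
Conditions: H2 (1 atm), Pd/C (10 wt%), THF–MeOH, rt
Reagents that add atoms: none
Why: Catalytic hydrogenolysis cleaves only the benzylic C–O bond, while the aryl methyl ethers, the chelated phenol and the flavone C2=C3 bond should be inert at atmospheric pressure and room temperature.

Compound list
1 | 3-(benzyloxy)-4-methoxybenzoic acid | COc1ccc(C(=O)O)cc1OCc1ccccc1 | starting material
2 | 3-(benzyloxy)-4-methoxybenzoyl chloride | COc1ccc(C(=O)Cl)cc1OCc1ccccc1 | intermediate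
3 | (E)-4-methoxybut-3-en-2-one | CO/C=C/C(C)=O | starting material
4 | lithium (E)-4-methoxybuta-1,3-dien-2-olate | C=C(O[Li])/C=C/OC | intermediate
5 | (E)-1-[3-(benzyloxy)-4-methoxyphenyl]-5-methoxypent-4-ene-1,3-dione | CO/C=C/C(=O)CC(=O)c1ccc(OC)c(OCc2ccccc2)c1 | intermediate
6 | 2-[3-(benzyloxy)-4-methoxyphenyl]-4H-pyran-4-one | O=c1ccoc(-c2ccc(OC)c(OCc3ccccc3)c2)c1 | intermediate
7 | dimethyl squarate (3,4-dimethoxycyclobut-3-ene-1,2-dione) | COC1=C(OC)C(=O)C1=O | starting material
8 | 2-[3-(benzyloxy)-4-methoxyphenyl]-6-lithio-4H-pyran-4-one | [Li]c1cc(=O)cc(-c2ccc(OC)c(OCc3ccccc3)c2)o1 | intermediate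
9 | lithium alkoxide of 10 (racemic) | O=C1C(OC)=C(OC)C1(O[Li])c1cc(=O)cc(-c2ccc(OC)c(OCc3ccccc3)c2)o1 | intermediate
10 | rac-4-{6-[3-(benzyloxy)-4-methoxyphenyl]-4-oxo-4H-pyran-2-yl}-4-hydroxy-2,3-dimethoxycyclobut-2-en-1-one | O=C1C(OC)=C(OC)C1(O)c1cc(=O)cc(-c2ccc(OC)c(OCc3ccccc3)c2)o1 | intermediate
11 | rac-4-{6-[3-(benzyloxy)-4-methoxyphenyl]-4-oxo-4H-pyran-2-yl}-2,3,4-trimethoxycyclobut-2-en-1-one | O=C1C(OC)=C(OC)C1(OC)c1cc(=O)cc(-c2ccc(OC)c(OCc3ccccc3)c2)o1 | intermediate
12 | (3Z)-4-{6-[3-(benzyloxy)-4-methoxyphenyl]-4-oxo-4H-pyran-2-yl}-2,3,4-trimethoxybuta-1,3-dien-1-one (dienylketene, pyranonyl cis to the ketene) | O=C=C(OC)/C(OC)=C(OC)\c1cc(=O)cc(-c2ccc(OC)c(OCc3ccccc3)c2)o1 | intermediate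
13 | rac-2-[3-(benzyloxy)-4-methoxyphenyl]-6,7,8-trimethoxy-4aH-chromene-4,5-dione | O=C1C(OC)=C(OC)C(OC)=C2OC(c3ccc(OC)c(OCc4ccccc4)c3)=CC(=O)C12 | intermediate
14 | 3'-O-benzylgardenin D (3'-benzyloxy-5-hydroxy-4',6,7,8-tetramethoxyflavone) | COc1ccc(-c2cc(=O)c3c(O)c(OC)c(OC)c(OC)c3o2)cc1OCc1ccccc1 | intermediate
15 | gardenin D (3',5-dihydroxy-4',6,7,8-tetramethoxyflavone) | COc1ccc(-c2cc(=O)c3c(O)c(OC)c(OC)c(OC)c3o2)cc1O | target

Total step count: 6. Longest linear sequence: 6 steps (1 → 15).

Steps most likely to fail

Step 3.
- **What may go wrong:** the lithiated pyranone may attack pyranone that has not yet been deprotonated. Deprotonation at C3 or C5 may compete and lead to ring opening. Residual amide may consume the squarate.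
- **Fallback (from 6, back at 10):** the carbanion is made from a carbon–iodine bond instead of a carbon–hydrogen bond.
  - Compound 6 is zincated at C6 with the mild base TMPZnCl·LiCl (TMP = 2,2,6,6-tetramethylpiperidyl; THF, rt). This reagent is expected to metalate chromones at the corresponding C2. The product is the chlorozinc pyranone F1.
  - Iodolysis with I2 gives 2-[3-(benzyloxy)-4-methoxyphenyl]-6-iodo-4H-pyran-4-one F2, which can be purified and its regiochemistry secured.
  - Iodine–magnesium exchange with i-PrMgCl·LiCl in THF at −78 °C gives the chloromagnesio pyranone F3, with no amine and no acidic pyranone present.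
  - Addition to 7 gives the chloromagnesium alkoxide F4, and an NH4Cl quench returns the route to 10.

Step 5.
- **What may go wrong:** the ketene may be diverted by dimerisation or by traces of water before it closes onto the pyranone. The substrate may also degrade at the temperature that ring opening needs.
- **Fallback (from 2, back at 15):** ring A is taken from the aromatic pool and ring C is closed last.
  - Acid chloride 2 acylates the phenol of purchased 2'-hydroxy-3',4',5',6'-tetramethoxyacetophenone F5 (pyridine, rt) to give the aryl ester F6.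
  - Baker–Venkataraman rearrangement (KOH, pyridine, 50 °C) moves the aroyl group to carbon and gives the 1,3-diketone F7.
  - Cyclodehydration (p-TsOH, toluene, reflux) gives 3'-benzyloxy-4',5,6,7,8-pentamethoxyflavone F8.
  - BCl3 in CH2Cl2 (−78 → 0 °C) cleaves the carbonyl-chelated 5-O-methyl group and the benzyl ether in one operation, which rejoins the route at 15.

Step 4.
- **What may go wrong:** alkylation of the hindered tertiary carbinol may be sluggish. Base-induced opening of the hydroxycyclobutenone, or loss of the pyranonyl group by retro-addition, may overtake it.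
- **Fallback (from 10, back at 14):** the methyl group is put on after ring A exists.
  - Carbinol 10 is itself heated (degassed p-xylene, 138 °C, Ar) in the parent 4-hydroxy version of the Moore ring expansion. This gives the hydroquinone 3'-benzyloxy-5,8-dihydroxy-4',6,7-trimethoxyflavone F9.
  - With MeI (1 equiv) and K2CO3 in acetone under Ar, only the 8-hydroxyl should be methylated, because the 5-hydroxyl is tied up in the hydrogen bond to the C4 carbonyl. This gives 14.

Further compounds
F1 | step 3 | 2-[3-(benzyloxy)-4-methoxyphenyl]-6-(chlorozincio)-4H-pyran-4-one | Cl[Zn]c1cc(=O)cc(-c2ccc(OC)c(OCc3ccccc3)c2)o1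
F2 | step 3 | 2-[3-(benzyloxy)-4-methoxyphenyl]-6-iodo-4H-pyran-4-one | Ic1cc(=O)cc(-c2ccc(OC)c(OCc3ccccc3)c2)o1
F3 | step 3 | 2-[3-(benzyloxy)-4-methoxyphenyl]-6-(chloromagnesio)-4H-pyran-4-one | Cl[Mg]c1cc(=O)cc(-c2ccc(OC)c(OCc3ccccc3)c2)o1
F4 | step 3 | chloromagnesium alkoxide of 10 (racemic) | O=C1C(OC)=C(OC)C1(O[Mg]Cl)c1cc(=O)cc(-c2ccc(OC)c(OCc3ccccc3)c2)o1
F5 | step 5 | 2'-hydroxy-3',4',5',6'-tetramethoxyacetophenone (purchased) | CC(=O)c1c(O)c(OC)c(OC)c(OC)c1OC
F6 | step 5 | 2-acetyl-3,4,5,6-tetramethoxyphenyl 3-(benzyloxy)-4-methoxybenzoate | CC(=O)c1c(OC)c(OC)c(OC)c(OC)c1OC(=O)c1ccc(OC)c(OCc2ccccc2)c1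
F7 | step 5 | 1-[3-(benzyloxy)-4-methoxyphenyl]-3-(2-hydroxy-3,4,5,6-tetramethoxyphenyl)propane-1,3-dione | COc1ccc(C(=O)CC(=O)c2c(O)c(OC)c(OC)c(OC)c2OC)cc1OCc1ccccc1
F8 | step 5 | 3'-benzyloxy-4',5,6,7,8-pentamethoxyflavone | COc1ccc(-c2cc(=O)c3c(OC)c(OC)c(OC)c(OC)c3o2)cc1OCc1ccccc1
F9 | step 4 | 3'-benzyloxy-5,8-dihydroxy-4',6,7-trimethoxyflavone | COc1ccc(-c2cc(=O)c3c(O)c(OC)c(OC)c(O)c3o2)cc1OCc1ccccc1
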